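Abbreviations used in names: R = (2E)-3,7-dimethyl-7-(triethylsilyloxy)oct-2-en-1-yl; ArB = 2,4-bis(tert-butyldimethylsilyloxy)-3-R-phenyl (ring B with its chain).
Remark on the chemistry: the ketene-acetal geometry of diene 29 and the E/Z composition of 28 are taken as inconsequential, because the carbons concerned end up in the aromatic ring A.

## Analysis of the target

The target 34 is a (3S)-isoflavanone: ring C (O1, C2, C3, C4, C4a, C8a) is a chroman-4-one fused to a phloroglucinol-type ring A with free hydroxyls on C5 and C7. C3 carries ring B, a 2',4'-dihydroxyphenyl group whose C3' bears an (E)-7-hydroxy-3,7-dimethyloct-2-enyl chain, that is, a geranyl group hydrated at its distal double bond. C3 is the only stereocentre; it is benzylic and alpha to the C4 ketone, so it can be lost through the enol or enolate under base and, more slowly, under acid, and no second centre can relay or restore it. The sensitive groups are four free phenols, a trisubstituted E alkene that is allylic to ring B and flanked by two phenols (acid closes it to a chroman, electrophilic halogen attacks it), and a tertiary alcohol that ionises under acid. The difficulty therefore lies less in the skeleton than in setting and keeping C3, in placing the chain between the two oxygens of ring B, and in finding protecting groups that leave without acid or base. The plan rests on the fact that ring A is joined to ring C only through C4a–C8a: its other carbons C5 to C8, with oxygen on C5 and C7, have the pattern of an acetoacetate-derived 1,3-dioxygenated diene. Ring A can thus be grown last, across the C4a=C8a double bond of a monocyclic 3-aryl-2,3-dihydropyran-4-one in which C3 is already in place.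

## Retrosynthetic reasoning

34 to 33. The last operation only removes three silyl ethers. Silyl groups are chosen for ring B and the tertiary alcohol because buffered fluoride takes them off without enolising C3 or protonating the alkene. Ring A needs no protection, since it is created as the free diphenol one step earlier.

33 to 26 and 29. The C4a–C5 and C8–C8a bonds are cut. They are the only pair that detaches a four-carbon unit carrying the 5,7-oxygens; a cut at O1–C8a or C4–C4a would keep a protected phloroglucinol as building block and bring acetal protecting groups back into the endgame. The gain is that the tricycle shrinks to monocycle 26 with C3 already set. The forward reaction must join the methylene terminus of 29 to C8a (the beta carbon of the vinylogous ester) and its ketene-acetal carbon to C4a. It must then expel hydrogen bromide and methanol so that the new ring aromatises, all without touching C3. The bromine of 26 is there to activate the double bond and to supply the oxidation level of the arene.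

29 to 28 to 27. The diene is the doubly O-silylated dienol form of acetoacetate 27, reached by two successive silylations.

26 to 23. The O1–C8a enol-ether bond and the C4a–Br bond are cut. Ring C is the cyclised form of β-hydroxy ynone 23. Bromine is introduced on the open-chain enaminone 24, where the carbon to be brominated is by far the most nucleophilic site. In the closed vinylogous ester it would have to compete with the trisubstituted alkene and with ring B. Closure of 25 by the primary hydroxyl then gives 26.

23 to 21 and 22. The ketone–alkyne bond is cut. Addition of acetylide 22 to the N-methoxy-N-methyl amide 21 stops at the ketone and leaves C3 alone.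

21 to 20 to 18. The C2–C3 bond is cut, which makes C3 the alpha carbon of arylacetyl imide 18 and C2 a one-carbon aldehyde electrophile. The oxazolidinone sets C3 in an aldol reaction of boron enolate 19. A boron enolate is preferred to the strongly Lewis acidic titanium-enolate conditions, which the tertiary silyl ether and the alkene would not survive. The auxiliary is then exchanged for the amide of 21.

18 to 14 and 15. The C1'–CH2 bond is cut: the enolate of the commercial acetyl imide 15 is arylated by bromide 14. This brings in the two-carbon unit and the auxiliary together. It also avoids any intermediate with a free 2'-phenol next to an acyl group (which would lactonise) and any hydroxide-mediated ester cleavage (which aryl silyl ethers would not survive).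

14 to 13 to 11. This is a protecting-group exchange. The acetals of 11 are needed to direct metalation, the silyl ethers of 14 for the fluoride endgame. The exchange is placed where the molecule has neither a stereocentre nor an acyl group.

11 to 8 and 6. The C3'–C1'' bond is cut. The C–H between the two acetal oxygens of 8 is the most acidic one. A lithium amide removes it without touching the C–Br bond, and the derived copper reagent 10 is allylated by 6. The bromine, present already in the commercial phenol 7, marks C1' for the later coupling, so no electrophilic halogenation is needed once the alkene is in the molecule.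

6 to 4 to 3 to 2 to 1. The chain comes from geranyl acetate 1, which already has the E alkene. Only the distal alkene has to be hydrated (2), the tertiary alcohol protected (3) and the acetate turned into a bromide (4, 6).

## Alternatives that were turned down

Alternative 1: The side chain is cut at C1''–C2'' (and at the C3''–methyl bond) and attached last to a finished, protected chromanol core. In the forward step Cp2ZrCl2 catalyses syn-methylalumination of alkyne A3, and zerovalent palladium couples the resulting alkenylalane with benzylic chloride A2 to give the trans-chromanol silyl ether A1.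
- For it: the carbometalation fixes the E geometry reliably, the alkene and the tertiary ether are absent during the whole core synthesis, and C3 sits next to a C4 silyl ether where it cannot enolise. Every step is known chemistry.
- Against it: the E alkene comes free of charge in 1, so the step buys nothing the chiral pool does not supply. A2 is a benzylic chloride flanked by two alkoxy groups; it ionises easily, and the excess Me3Al threatens both it and the four acetals. The step forms no bond of the isoflavanone skeleton, so the whole tricycle still has to be made beforehand.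
- Endgame: after A1 the C4 oxygen must be unmasked and oxidised, and four acetals removed with acid from a product whose C3 epimerises, whose alkene cyclises onto the phenols and whose tertiary alcohol ionises.
- Comparison: this plan is stronger on reliability and on protecting C3 until late. The chosen plan offers a fluoride-only endgame and spends its key step on the skeleton itself (two C–C bonds and ring A).

Alternative 2: Ring B is dismantled into a four-carbon unit, the unsaturated diazo ketone A6 carried on a chromanol, and a two-carbon unit, the siloxyalkyne A5 that bears the chain. Irradiation of A6 gives a vinylketene by Wolff rearrangement; [2+2] addition to A5, four-electron ring opening and six-electron electrocyclisation then give the phenol A4.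
- For it: one step assembles the crowded 1,2,3,4-substituted ring B with the chain between two differentiated oxygens, the benzannulation type is precedented and regiochemically predictable, and C3 is stored at the chromanol level.
- Against it: ring B is the one part that comes from a commercial benzene (7) in two operations, so a benzannulation is spent where none is needed. A6 requires a complete chromanol with a diazo ketone arm. A5 is a skipped enyne with a labile ynol ether and a doubly activated CH2 that can isomerise, and its alkene can trap the ketene.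
- Endgame: after A4, five silyl groups of three kinds must be differentiated to oxidise C4 selectively.
- Comparison: both plans are benzannulations, and this one is the better precedented. It builds the cheap ring, whereas the chosen plan builds ring A and so completes the skeleton with far shorter access to its precursors.

Alternative 3: The O1–C8a bond is cut. The open-chain bromo diol A8 comes from a syn-aldol reaction between the ring-B arylacetyl imide and a ring-A bromobenzaldehyde, followed by reduction. A copper-catalysed intramolecular etherification of Ullmann type then closes ring C and gives the trans-chroman-4-ol A7.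
- For it: every step is established, the aldol joins rings A and B and sets C3 in one operation, six-membered C–O closure is dependable, and C3 is not epimerisable at the chromanol stage.
- Against it: the endgame. C4 must be oxidised and four acetals removed with acid, the very conditions under which C3, the alkene and the tertiary alcohol of this target suffer. The coupling also needs base at elevated temperature.
- Comparison: on certainty this is the stronger plan, and its logic is kept as the fallback for step 16. It is of similar length. The chosen plan delivers ring A directly as the free diphenol, keeps C4 at the ketone level throughout and ends with fluoride instead of acid.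

Key step: step 16

## Route

Step 1
Reactants: 1 geranyl acetate
Product: 2 (2E)-7-hydroxy-3,7-dimethyloct-2-en-1-yl acetate
Conditions: Hg(OAc)2 (1.0 equiv), THF/H2O, 0 °C; then NaBH4, aq. NaOH, 0 °C
Reagents that add atoms: water, O
Why: Markovnikov oxymercuration–demercuration; the 6,7-alkene is the more electron-rich one because the 2,3-alkene is deactivated by the allylic acetate, so one equivalent of the divalent mercury salt should hydrate only the distal double bond; no stereocentre is formed.

Step 2
Reactants: 2 (2E)-7-hydroxy-3,7-dimethyloct-2-en-1-yl acetate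
Product: 3 (2E)-3,7-dimethyl-7-(triethylsilyloxy)oct-2-en-1-yl acetate (R–OAc)
Conditions: TESOTf, 2,6-lutidine, CH2Cl2, −78 → 0 °C
Reagents that add atoms: triethylsilyl triflate, CC[Si](CC)(CC)OS(=O)(=O)C(F)(F)F
Why: Silylation of a tertiary alcohol needs the silyl triflate; the buffered conditions leave the allylic acetate and the alkene untouched.

Step 3
Reactants: 3 R–OAc
Product: 4 (2E)-3,7-dimethyl-7-(triethylsilyloxy)oct-2-en-1-ol (R–OH)
Conditions: K2CO3 (cat.), MeOH, 25 °C
Reagents that add atoms: none
Why: Transesterification of the acetate with methanol; a tertiary triethylsilyl ether is stable to carbonate in methanol.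

Step 4
Reactants: 4 R–OH
Product: 6 (2E)-1-bromo-3,7-dimethyl-7-(triethylsilyloxy)oct-2-ene (R–Br), via allylic mesylate 5 (not isolated)
Conditions: MsCl, Et3N, THF, −40 °C; then LiBr, 0 °C
Reagents that add atoms: lithium bromide, [Li+].[Br-]
Why: Mesylation and in situ SN2 displacement by bromide under acid-free conditions should keep the silyl ether and the E geometry; the bromide is used crude.

Step 5
Reactants: 7 4-bromoresorcinol
Product: 8 1-bromo-2,4-bis(methoxymethoxy)benzene
Conditions: MOMCl, i-Pr2NEt, CH2Cl2, 0 → 25 °C
Reagents that add atoms: chloromethyl methyl ether, COCCl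
Why: Acetal protection of both phenols; the two OCH2OCH3 groups are the directing groups for the next step.

Step 6
Reactants: 8 1-bromo-2,4-bis(methoxymethoxy)benzene; 6 R–Br
Product: 11 1-bromo-2,4-bis(methoxymethoxy)-3-R-benzene, via aryllithium 9 (not isolated), via arylcopper 10 (not isolated)
Conditions: lithium 2,2,6,6-tetramethylpiperidide, THF, −78 °C; CuBr·SMe2, −78 → −40 °C; then 6, −40 → 0 °C
Reagents that add atoms: none
Why: Directed ortho-metalation: the C–H between the two acetal oxygens is the most acidic, and an amide base (not an alkyllithium) leaves the C–Br bond intact; transmetalation to monovalent copper and SN2 allylation should place the chain between the oxygens with retention of the E alkene.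

Step 7
Reactants: 11 1-bromo-2,4-bis(methoxymethoxy)-3-R-benzene
Product: 13 4-bromo-2-R-benzene-1,3-diol, via bis(trimethylsilyl) ether 12 (not isolated)
Conditions: TMSOTf, 2,2'-bipyridyl, MeCN, 0 → 25 °C; then H2O
Reagents that add atoms: none
Why: Silyl triflate/bipyridyl cleavage of aromatic methoxymethyl ethers runs without protic acid, so the phenols should not add to the neighbouring alkene and the tertiary silyl ether should not ionise.

Step 8
Reactants: 13 4-bromo-2-R-benzene-1,3-diol
Product: 14 1-bromo-2,4-bis(tert-butyldimethylsilyloxy)-3-R-benzene (ArB–Br)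
Conditions: TBSOTf, 2,6-lutidine, CH2Cl2, 0 → 25 °C
Reagents that add atoms: tert-butyldimethylsilyl triflate, CC(C)(C)[Si](C)(C)OS(=O)(=O)C(F)(F)F
Why: The silyl triflate silylates both hindered phenols; aryl tert-butyldimethylsilyl ethers survive all later steps and leave with fluoride at the end.

Step 9
Reactants: 14 ArB–Br; 15 (4S)-3-acetyl-4-benzyl-1,3-oxazolidin-2-one
Product: 18 (4S)-4-benzyl-3-(ArB-acetyl)-1,3-oxazolidin-2-one, via lithium enolate 16 (not isolated), via zinc enolate 17 (not isolated)
Conditions: 15 (2 equiv), LiN(SiMe3)2, THF, −78 °C; ZnCl2, −78 → 0 °C; then 14, Pd(dba)2 (5 mol%), P(t-Bu)3 (10 mol%), THF, 25–50 °C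
Reagents that add atoms: none
Why: Negishi-type α-arylation of a zinc imide enolate under zerovalent palladium with a bulky trialkylphosphine; the weakly basic zinc enolate tolerates the aryl silyl ethers, and the two-carbon unit arrives already attached to the auxiliary, so no free 2'-phenol ever stands next to an acyl group.

Step 10
Reactants: 18 (4S)-4-benzyl-3-(ArB-acetyl)-1,3-oxazolidin-2-one
Product: 20 (4S)-4-benzyl-3-[(2S)-2-ArB-3-hydroxypropanoyl]-1,3-oxazolidin-2-one, via boron enolate 19 (not isolated)
Conditions: Bu2BOTf, i-Pr2NEt, CH2Cl2, −78 → 0 °C; HCHO (gas, from cracked paraformaldehyde), −78 °C; pH 7 buffer, MeOH, H2O2, 0 °C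
Reagents that add atoms: formaldehyde, C=O
Why: Evans syn-aldol manifold with formaldehyde: the Z boron enolate reacts through a Zimmerman–Traxler chair in which the auxiliary carbonyl points away from the enolate oxygen, so the (4S)-benzyl group directs formaldehyde to the face that gives the (S)-centre, the future C3; the boron Lewis acid is mild enough for the tertiary silyl ether and the alkene.

Step 11
Reactants: 20 (4S)-4-benzyl-3-[(2S)-2-ArB-3-hydroxypropanoyl]-1,3-oxazolidin-2-one
Product: 21 (2S)-2-ArB-3-hydroxy-N-methoxy-N-methylpropanamide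
Conditions: MeNHOMe·HCl, Me3Al, CH2Cl2, −20 → 0 °C; aq. potassium sodium tartrate
Reagents that add atoms: N,O-dimethylhydroxylamine hydrochloride, CNOC.Cl
Why: Aminolysis of the imide by the aluminium amide (Weinreb amide formation); the free β-hydroxyl becomes an aluminium alkoxide that directs attack to the exocyclic carbonyl, and the non-basic medium should not epimerise C3.

Step 12
Reactants: 21 (2S)-2-ArB-3-hydroxy-N-methoxy-N-methylpropanamide; 22 ethynylmagnesium bromide
Product: 23 (4S)-4-ArB-5-hydroxypent-1-yn-3-one
Conditions: 22 (4 equiv), THF, −20 → 0 °C; cold aq. NaHSO4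
Reagents that add atoms: none
Why: Weinreb ketone synthesis: the first equivalent deprotonates the hydroxyl, the chelated tetrahedral intermediate prevents over-addition, and the cold acidic quench keeps the released hydroxylamine protonated so that it cannot add to the ynone.

Step 13
Reactants: 23 (4S)-4-ArB-5-hydroxypent-1-yn-3-one
Product: 26 (3S)-5-bromo-3-ArB-2,3-dihydro-4H-pyran-4-one, via enaminone 24 (not isolated), via bromo enaminone 25 (not isolated)
Conditions: morpholine (1.05 equiv), CH2Cl2, −40 °C; NBS (1.0 equiv), −78 °C; TsOH·H2O (1.1 equiv), −78 → 0 °C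
Reagents that add atoms: N-bromosuccinimide, O=C1CCC(=O)N1Br
Why: Aza-Michael addition to the terminal ynone gives the E enaminone, whose alpha carbon is far more nucleophilic than the trisubstituted alkene or ring B, so bromination should occur only there; acid then drives addition–elimination by the primary hydroxyl with loss of morpholine (the enaminone route to 3-halo chromones, here with an aliphatic hydroxyl), and C3 is safe because the carbonyl is a vinylogous amide during the basic phase.

Step 14
Reactants: 27 methyl acetoacetate
Product: 28 methyl 3-(trimethylsilyloxy)but-2-enoate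
Conditions: TMSCl, Et3N, hexane, 25 °C
Reagents that add atoms: chlorotrimethylsilane, C[Si](C)(C)Cl
Why: O-silylation of the enolised β-keto ester gives the silyl enol ether; the E/Z mixture is used as such.

Step 15
Reactants: 28 methyl 3-(trimethylsilyloxy)but-2-enoate
Product: 29 1-methoxy-1,3-bis(trimethylsilyloxy)buta-1,3-diene
Conditions: LiN(i-Pr)2, THF, −78 °C; TMSCl, −78 → 0 °C
Reagents that add atoms: chlorotrimethylsilane, C[Si](C)(C)Cl
Why: γ-Deprotonation of the vinylogous ester and O-silylation of the dienolate give the bis(silyloxy)diene, a masked acetoacetate dianion; it is distilled and used at once.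

Step 16
Reactants: 26 (3S)-5-bromo-3-ArB-2,3-dihydro-4H-pyran-4-one; 29 1-methoxy-1,3-bis(trimethylsilyloxy)buta-1,3-diene
Product: 33 (3S)-3-ArB-5,7-dihydroxychroman-4-one, via open-chain conjugate adduct 30 (not isolated), via bicyclic bromo ketal 31 (not isolated), via bis(trimethylsilyl) ether 32 (not isolated)
Conditions: 29 (2.5 equiv), 2,6-di-tert-butyl-4-methylpyridine (3 equiv), CH2Cl2, −78 °C; TMSOTf (1.3 equiv, added last), −78 → 0 °C; aq. NaHCO3; then citric acid, MeOH, 0 °C
Reagents that add atoms: none
Why: Proposed new method: TMSOTf silylates the C4 carbonyl of 26 to a 4-silyloxy oxocarbenium ion whose electrophilic carbon is C8a, and the methylene terminus of 29 adds there (C8–C8a bond). The resulting trioxygen-stabilised carbenium ion at C5 is then captured by the bromo silyl enol ether carbon C4a (C4a–C5 bond) in a 6-(enolexo)-exo-trig closure, which completes a stepwise polar [4+2] annulation and gives 31; the open form 30 can re-enter by re-silylation of its ester. The closest known reaction types are silyl triflate-mediated conjugate additions of 1,3-bis(silyloxy)dienes to pyranone- and chromone-derived oxocarbenium ions, and cycloaddition–aromatisation of 1,3-dioxygenated silyloxy dienes with halo quinones and halo enones. Ionisation of the mixed ketal (loss of methoxytrimethylsilane), proton loss from C8 and syn-elimination of hydrogen bromide across C4a–C8a, driven by aromatisation, should give 32, and mild acid then frees the two phenols; the bromine supplies the oxidation level. No stereocentre is created. The selectivity needed is regiochemical (diene terminus to C8a, ketene-acetal carbon to C4a) and is fixed by the polarity of both partners. The configuration at C3 is protected by adding TMSOTf last at −78 °C so that the cation is trapped at once, by the absence of any unhindered base, and by the hindered pyridine that takes up triflic acid and hydrogen bromide.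

Step 17
Reactants: 33 (3S)-3-ArB-5,7-dihydroxychroman-4-one
Product: 34 (3S)-3-{2,4-dihydroxy-3-[(2E)-7-hydroxy-3,7-dimethyloct-2-en-1-yl]phenyl}-5,7-dihydroxy-2,3-dihydro-4H-chromen-4-one
Conditions: HF·pyridine, pyridine, THF, 0 → 25 °C
Reagents that add atoms: none
Why: Fluoride-mediated desilylation; pyridine-buffered HF should cleave the two aryl silyl ethers and the tertiary triethylsilyl ether without base (no enolisation at C3) and without strong acid (no chroman formation, no tertiary cation).

## Compound list

1 | geranyl acetate, (2E)-3,7-dimethylocta-2,6-dien-1-yl acetate | CC(C)=CCC/C(C)=C/COC(C)=O | starting material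
2 | (2E)-7-hydroxy-3,7-dimethyloct-2-en-1-yl acetate | CC(C)(O)CCC/C(C)=C/COC(C)=O | intermediate
3 | (2E)-3,7-dimethyl-7-(triethylsilyloxy)oct-2-en-1-yl acetate | CC[Si](CC)(CC)OC(C)(C)CCC/C(C)=C/COC(C)=O | intermediate
4 | (2E)-3,7-dimethyl-7-(triethylsilyloxy)oct-2-en-1-ol | CC[Si](CC)(CC)OC(C)(C)CCC/C(C)=C/CO | intermediate
5 | (2E)-3,7-dimethyl-7-(triethylsilyloxy)oct-2-en-1-yl methanesulfonate | CC[Si](CC)(CC)OC(C)(C)CCC/C(C)=C/COS(C)(=O)=O | intermediate (not isolated)
6 | (2E)-1-bromo-3,7-dimethyl-7-(triethylsilyloxy)oct-2-ene | CC[Si](CC)(CC)OC(C)(C)CCC/C(C)=C/CBr | intermediate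
7 | 4-bromoresorcinol (4-bromobenzene-1,3-diol) | Oc1ccc(Br)c(O)c1 | starting material
8 | 1-bromo-2,4-bis(methoxymethoxy)benzene | COCOc1ccc(Br)c(OCOC)c1 | intermediate
9 | [3-bromo-2,6-bis(methoxymethoxy)phenyl]lithium | [Li]c1c(OCOC)ccc(Br)c1OCOC | intermediate (not isolated)
10 | [3-bromo-2,6-bis(methoxymethoxy)phenyl]copper | [Cu]c1c(OCOC)ccc(Br)c1OCOC | intermediate (not isolated)
11 | 1-bromo-2,4-bis(methoxymethoxy)-3-R-benzene | C/C(=C\Cc1c(OCOC)ccc(Br)c1OCOC)CCCC(C)(C)O[Si](CC)(CC)CC | intermediate
12 | 1-bromo-3-R-2,4-bis(trimethylsilyloxy)benzene | C/C(=C\Cc1c(O[Si](C)(C)C)ccc(Br)c1O[Si](C)(C)C)CCCC(C)(C)O[Si](CC)(CC)CC | intermediate (not isolated)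
13 | 4-bromo-2-R-benzene-1,3-diol | C/C(=C\Cc1c(O)ccc(Br)c1O)CCCC(C)(C)O[Si](CC)(CC)CC | intermediate
14 | 1-bromo-2,4-bis(tert-butyldimethylsilyloxy)-3-R-benzene (ArB–Br) | C/C(=C\Cc1c(O[Si](C)(C)C(C)(C)C)ccc(Br)c1O[Si](C)(C)C(C)(C)C)CCCC(C)(C)O[Si](CC)(CC)CC | intermediate
15 | (4S)-3-acetyl-4-benzyl-1,3-oxazolidin-2-one | CC(=O)N1[C@@H](Cc2ccccc2)COC1=O | starting material
16 | lithium enolate of 15 | [Li]OC(=C)N1[C@@H](Cc2ccccc2)COC1=O | intermediate (not isolated)
17 | chlorozinc enolate of 15 | Cl[Zn]OC(=C)N1[C@@H](Cc2ccccc2)COC1=O | intermediate (not isolated)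
18 | (4S)-4-benzyl-3-(ArB-acetyl)-1,3-oxazolidin-2-one | C/C(=C\Cc1c(O[Si](C)(C)C(C)(C)C)ccc(CC(=O)N2[C@@H](Cc3ccccc3)COC2=O)c1O[Si](C)(C)C(C)(C)C)CCCC(C)(C)O[Si](CC)(CC)CC | intermediate
19 | (Z)-dibutylboron enolate of 18 | C/C(=C\Cc1c(O[Si](C)(C)C(C)(C)C)ccc(/C=C(\OB(CCCC)CCCC)N2[C@@H](Cc3ccccc3)COC2=O)c1O[Si](C)(C)C(C)(C)C)CCCC(C)(C)O[Si](CC)(CC)CC | intermediate (not isolated)
20 | (4S)-4-benzyl-3-[(2S)-2-ArB-3-hydroxypropanoyl]-1,3-oxazolidin-2-one | C/C(=C\Cc1c(O[Si](C)(C)C(C)(C)C)ccc([C@@H](CO)C(=O)N2[C@@H](Cc3ccccc3)COC2=O)c1O[Si](C)(C)C(C)(C)C)CCCC(C)(C)O[Si](CC)(CC)CC | intermediate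
21 | (2S)-2-ArB-3-hydroxy-N-methoxy-N-methylpropanamide | C/C(=C\Cc1c(O[Si](C)(C)C(C)(C)C)ccc([C@@H](CO)C(=O)N(C)OC)c1O[Si](C)(C)C(C)(C)C)CCCC(C)(C)O[Si](CC)(CC)CC | intermediate
22 | ethynylmagnesium bromide | C#C[Mg]Br | starting material
23 | (4S)-4-ArB-5-hydroxypent-1-yn-3-one | C/C(=C\Cc1c(O[Si](C)(C)C(C)(C)C)ccc([C@@H](CO)C(=O)C#C)c1O[Si](C)(C)C(C)(C)C)CCCC(C)(C)O[Si](CC)(CC)CC | intermediate
24 | (1E,4S)-4-ArB-5-hydroxy-1-(morpholin-4-yl)pent-1-en-3-one | C/C(=C\Cc1c(O[Si](C)(C)C(C)(C)C)ccc([C@@H](CO)C(=O)/C=C/N2CCOCC2)c1O[Si](C)(C)C(C)(C)C)CCCC(C)(C)O[Si](CC)(CC)CC | intermediate (not isolated)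
25 | (1Z,4S)-2-bromo-4-ArB-5-hydroxy-1-(morpholin-4-yl)pent-1-en-3-one | C/C(=C\Cc1c(O[Si](C)(C)C(C)(C)C)ccc([C@@H](CO)C(=O)/C(Br)=C/N2CCOCC2)c1O[Si](C)(C)C(C)(C)C)CCCC(C)(C)O[Si](CC)(CC)CC | intermediate (not isolated)
26 | (3S)-5-bromo-3-ArB-2,3-dihydro-4H-pyran-4-one | C/C(=C\Cc1c(O[Si](C)(C)C(C)(C)C)ccc([C@H]2COC=C(Br)C2=O)c1O[Si](C)(C)C(C)(C)C)CCCC(C)(C)O[Si](CC)(CC)CC | intermediate
27 | methyl acetoacetate | COC(=O)CC(C)=O | starting material
28 | methyl 3-(trimethylsilyloxy)but-2-enoate (E/Z mixture) | COC(=O)C=C(C)O[Si](C)(C)C | intermediate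
29 | 1-methoxy-1,3-bis(trimethylsilyloxy)buta-1,3-diene | C=C(O[Si](C)(C)C)/C=C(\OC)O[Si](C)(C)C | intermediate
30 | methyl 4-[(5S)-5-ArB-3-bromo-4-(trimethylsilyloxy)-5,6-dihydro-2H-pyran-2-yl]-3-(trimethylsilyloxy)but-2-enoate (mixture at C2 of the pyran) | C/C(=C\Cc1c(O[Si](C)(C)C(C)(C)C)ccc([C@H]2COC(CC(O[Si](C)(C)C)=CC(=O)OC)C(Br)=C2O[Si](C)(C)C)c1O[Si](C)(C)C(C)(C)C)CCCC(C)(C)O[Si](CC)(CC)CC | intermediate (not isolated)
31 | (3S)-3-ArB-4a-bromo-5-methoxy-5,7-bis(trimethylsilyloxy)-2,3,4a,5,8,8a-hexahydro-4H-chromen-4-one (mixture at C4a, C5, C8a) | C/C(=C\Cc1c(O[Si](C)(C)C(C)(C)C)ccc([C@H]2COC3CC(O[Si](C)(C)C)=CC(OC)(O[Si](C)(C)C)C3(Br)C2=O)c1O[Si](C)(C)C(C)(C)C)CCCC(C)(C)O[Si](CC)(CC)CC | intermediate (not isolated)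
32 | (3S)-3-ArB-5,7-bis(trimethylsilyloxy)chroman-4-one | C/C(=C\Cc1c(O[Si](C)(C)C(C)(C)C)ccc([C@H]2COc3cc(O[Si](C)(C)C)cc(O[Si](C)(C)C)c3C2=O)c1O[Si](C)(C)C(C)(C)C)CCCC(C)(C)O[Si](CC)(CC)CC | intermediate (not isolated)
33 | (3S)-3-ArB-5,7-dihydroxychroman-4-one | C/C(=C\Cc1c(O[Si](C)(C)C(C)(C)C)ccc([C@H]2COc3cc(O)cc(O)c3C2=O)c1O[Si](C)(C)C(C)(C)C)CCCC(C)(C)O[Si](CC)(CC)CC | intermediate
34 | (3S)-3-{2,4-dihydroxy-3-[(2E)-7-hydroxy-3,7-dimethyloct-2-en-1-yl]phenyl}-5,7-dihydroxy-2,3-dihydro-4H-chromen-4-one | C/C(=C\Cc1c(O)ccc([C@H]2COc3cc(O)cc(O)c3C2=O)c1O)CCCC(C)(C)O | target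

## Step count and least certain steps

Total: 17 steps. Longest linear sequence: 14 steps (steps 1–4, 6–13, 16 and 17, from geranyl acetate).

Step 16 (key step, proposed new method). Four processes are the most likely to go wrong:
- Silyl transfer may outrun the ring closure, so that the open-chain adduct accumulates and does not close.
- Ring C may open by β-elimination of O1 from C8a once C7 has become a ketone.
- Halophilic debromination of the bicyclic intermediate by excess diene would remove the oxidation level needed for aromatisation.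
- Proton loss from C3 of the oxocarbenium ion would erode the configuration.

Fallback with known chemistry, in which ring C is closed by C–O coupling on a preformed aromatic ring A; it sets out from 14 and comes back at 33. Bromide 14 is coupled as in step 9 with the zinc enolate of (4R)-3-acetyl-4-benzyl-1,3-oxazolidin-2-one to give the imide F1 with the enantiomeric auxiliary. Its dibutylboron enolate should add to 2-bromo-4,6-bis(methoxymethoxy)benzaldehyde in a syn-aldol reaction to give F2. The enantiomeric auxiliary is needed because here the imide carbonyl becomes C2 and the aldehyde carbon C4. LiBH4 removes the auxiliary and gives diol F3. CuI with 1,10-phenanthroline and K3PO4 in toluene at 90 °C closes the O1–C8a bond to the trans-chroman-4-ol F4, in which C3 cannot enolise. Dess–Martin oxidation gives the isoflavanone F5, and TMSOTf/2,2'-bipyridyl followed by water frees the 5- and 7-hydroxyls to give 33.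

Step 13. The amine may cause proton exchange at C3 or dehydration of the β-hydroxy ynone before the conjugate addition is complete, and any ynone left unconverted would let the bromine source attack the side-chain alkene instead. Fallback, from 23 back to 26 without any amine: cyclisation of 23 with catalytic Ph3PAuNTf2 (monovalent gold) in CH2Cl2 in the presence of NBS, so that the 6-endo oxyauration is followed by bromo-deauration and the C–Br bond forms at the organometallic stage instead of on an enaminone; no new isolable compound arises.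

Step 10. Monomeric formaldehyde may repolymerise before the boron enolate captures it, which would leave the conversion low, and prolonged contact may cost diastereoselectivity. Fallback, from 14 back to 20, which forms the C3–C1' bond under auxiliary control instead of the C2–C3 bond: the chlorozinc enolate of (4S)-4-benzyl-3-[3-(triethylsilyloxy)propanoyl]-1,3-oxazolidin-2-one F6 is arylated by 14 under the palladium conditions of step 9. The aryl group is expected to enter anti to the benzyl group of the chelated enolate and so give the (2S)-imide F7; pyridinium tosylate in methanol at 0 °C then removes the primary silyl ether and gives 20.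

Step 9. Proton transfer from the more acidic product to the zinc enolate, thermal fragmentation of the zinc imide enolate, or slow oxidative addition to the hindered, electron-rich bromide may stall the coupling. Fallback, from 14 back to 18 through an ester instead of the imide enolate: palladium-catalysed coupling of 14 with commercial (2-tert-butoxy-2-oxoethyl)zinc chloride gives tert-butyl ester F8. TMSOTf/2,6-lutidine then water cleaves it to acid F9 without hydroxide. Pivaloyl chloride/Et3N converts F9 into the mixed anhydride F10, which acylates (4S)-4-benzyl-1,3-oxazolidin-2-one in the presence of LiCl to give 18.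

## Further compounds

F1 | step 16 | (4R)-4-benzyl-3-(ArB-acetyl)-1,3-oxazolidin-2-one | C/C(=C\Cc1c(O[Si](C)(C)C(C)(C)C)ccc(CC(=O)N2[C@H](Cc3ccccc3)COC2=O)c1O[Si](C)(C)C(C)(C)C)CCCC(C)(C)O[Si](CC)(CC)CC
F2 | step 16 | (4R)-4-benzyl-3-{(2R,3R)-2-ArB-3-[2-bromo-4,6-bis(methoxymethoxy)phenyl]-3-hydroxypropanoyl}-1,3-oxazolidin-2-one | C/C(=C\Cc1c(O[Si](C)(C)C(C)(C)C)ccc([C@H]([C@@H](O)c2c(Br)cc(OCOC)cc2OCOC)C(=O)N3[C@H](Cc4ccccc4)COC3=O)c1O[Si](C)(C)C(C)(C)C)CCCC(C)(C)O[Si](CC)(CC)CC
F3 | step 16 | (1R,2S)-2-ArB-1-[2-bromo-4,6-bis(methoxymethoxy)phenyl]propane-1,3-diol | C/C(=C\Cc1c(O[Si](C)(C)C(C)(C)C)ccc([C@@H](CO)[C@@H](O)c2c(Br)cc(OCOC)cc2OCOC)c1O[Si](C)(C)C(C)(C)C)CCCC(C)(C)O[Si](CC)(CC)CC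
F4 | step 16 | (3S,4R)-3-ArB-5,7-bis(methoxymethoxy)chroman-4-ol (trans) | C/C(=C\Cc1c(O[Si](C)(C)C(C)(C)C)ccc([C@H]2COc3cc(OCOC)cc(OCOC)c3[C@@H]2O)c1O[Si](C)(C)C(C)(C)C)CCCC(C)(C)O[Si](CC)(CC)CC
F5 | step 16 | (3S)-3-ArB-5,7-bis(methoxymethoxy)chroman-4-one | C/C(=C\Cc1c(O[Si](C)(C)C(C)(C)C)ccc([C@H]2COc3cc(OCOC)cc(OCOC)c3C2=O)c1O[Si](C)(C)C(C)(C)C)CCCC(C)(C)O[Si](CC)(CC)CC
F0 | step 13 | none | none
F6 | step 10 | (4S)-4-benzyl-3-[3-(triethylsilyloxy)propanoyl]-1,3-oxazolidin-2-one | CC[Si](CC)(CC)OCCC(=O)N1[C@@H](Cc2ccccc2)COC1=O
F7 | step 10 | (4S)-4-benzyl-3-[(2S)-2-ArB-3-(triethylsilyloxy)propanoyl]-1,3-oxazolidin-2-one | C/C(=C\Cc1c(O[Si](C)(C)C(C)(C)C)ccc([C@@H](CO[Si](CC)(CC)CC)C(=O)N2[C@@H](Cc3ccccc3)COC2=O)c1O[Si](C)(C)C(C)(C)C)CCCC(C)(C)O[Si](CC)(CC)CC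
F8 | step 9 | tert-butyl ArB-acetate | C/C(=C\Cc1c(O[Si](C)(C)C(C)(C)C)ccc(CC(=O)OC(C)(C)C)c1O[Si](C)(C)C(C)(C)C)CCCC(C)(C)O[Si](CC)(CC)CC
F9 | step 9 | ArB-acetic acid | C/C(=C\Cc1c(O[Si](C)(C)C(C)(C)C)ccc(CC(=O)O)c1O[Si](C)(C)C(C)(C)C)CCCC(C)(C)O[Si](CC)(CC)CC
F10 | step 9 | ArB-acetic pivalic anhydride | C/C(=C\Cc1c(O[Si](C)(C)C(C)(C)C)ccc(CC(=O)OC(=O)C(C)(C)C)c1O[Si](C)(C)C(C)(C)C)CCCC(C)(C)O[Si](CC)(CC)CC
A1 | alternative 1 | trans-4-(tert-butyldimethylsilyloxy)-3-[2,4-bis(methoxymethoxy)-3-R-phenyl]-5,7-bis(methoxymethoxy)chroman | C/C(=C\Cc1c(OCOC)ccc([C@H]2COc3cc(OCOC)cc(OCOC)c3[C@@H]2O[Si](C)(C)C(C)(C)C)c1OCOC)CCCC(C)(C)O[Si](CC)(CC)CC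
A2 | alternative 1 | trans-4-(tert-butyldimethylsilyloxy)-3-[3-(chloromethyl)-2,4-bis(methoxymethoxy)phenyl]-5,7-bis(methoxymethoxy)chroman | ClCc1c(OCOC)ccc([C@H]2COc3cc(OCOC)cc(OCOC)c3[C@@H]2O[Si](C)(C)C(C)(C)C)c1OCOC
A3 | alternative 1 | 6-methyl-6-(triethylsilyloxy)hept-1-yne | C#CCCCC(C)(C)O[Si](CC)(CC)CC
A4 | alternative 2 | cis-5,7-bis(tert-butyldimethylsilyloxy)-3-[2-hydroxy-3-R-4-(triisopropylsilyloxy)phenyl]-4-(triethylsilyloxy)chroman | C/C(=C\Cc1c(O[Si](C(C)C)(C(C)C)C(C)C)ccc([C@H]2COc3cc(O[Si](C)(C)C(C)(C)C)cc(O[Si](C)(C)C(C)(C)C)c3[C@H]2O[Si](CC)(CC)CC)c1O)CCCC(C)(C)O[Si](CC)(CC)CC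
A5 | alternative 2 | {[(4E)-5,9-dimethyl-9-(triethylsilyloxy)dec-4-en-1-yn-1-yl]oxy}triisopropylsilane | C/C(=C\CC#CO[Si](C(C)C)(C(C)C)C(C)C)CCCC(C)(C)O[Si](CC)(CC)CC
A6 | alternative 2 | (3E)-4-[cis-5,7-bis(tert-butyldimethylsilyloxy)-4-(triethylsilyloxy)chroman-3-yl]-1-diazobut-3-en-2-one | [N-]=[N+]=CC(=O)/C=C/[C@H]1COc2cc(O[Si](C)(C)C(C)(C)C)cc(O[Si](C)(C)C(C)(C)C)c2[C@H]1O[Si](CC)(CC)CC
A7 | alternative 3 | trans-3-[2,4-bis(methoxymethoxy)-3-R-phenyl]-5,7-bis(methoxymethoxy)chroman-4-ol | C/C(=C\Cc1c(OCOC)ccc([C@H]2COc3cc(OCOC)cc(OCOC)c3[C@@H]2O)c1OCOC)CCCC(C)(C)O[Si](CC)(CC)CC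
A8 | alternative 3 | (1R,2S)-1-[2-bromo-4,6-bis(methoxymethoxy)phenyl]-2-[2,4-bis(methoxymethoxy)-3-R-phenyl]propane-1,3-diol | C/C(=C\Cc1c(OCOC)ccc([C@@H](CO)[C@@H](O)c2c(Br)cc(OCOC)cc2OCOC)c1OCOC)CCCC(C)(C)O[Si](CC)(CC)CC
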